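**Retrosynthetic overview**
1. The target is opened by a retro-intramolecular Diels–Alder reaction (cyclopentane and ester-bearing cyclohexene) to a 7,8-trans-disubstituted bicyclo[4.2.0]octa-2,4-diene, which is the 6π valence isomer of a trans-7,8-disubstituted cycloocta-1,3,5-triene (cyclobutane and cyclohexadiene).
2. The triene comes from a 2,3-trans-disubstituted cycloocta-4,6-dienone by enol triflate formation and reduction.
3. Key disconnection: the eight-membered ketone comes from a one-carbon ring expansion (carbenoid 1,2-shift) of a 2-alkylcyclohepta-3,5-dienone; the ring-expanded enolate is alkylated in the same flask with methyl 6-bromosorbate.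
4. The cycloheptadienone comes from an enantioselective 1,8-addition of a decenylzirconium reagent to tropone; the chain is made from 7-bromohept-1-ene and (E)-1-bromopropene, the arm from sorbic acid.
5. Ring order: seven-membered ring (bought), then eight-membered ring (ring expansion), then cyclobutane plus cyclohexadiene (6π), then cyclopentane plus cyclohexene (Diels–Alder).

Assumption: ring atoms of the target are labelled C1–C13 in the order in which they stand in the target SMILES (C1 carries the chain, C13 the ester); 2 is bought as the pure E isomer; the ligand enantiomer named in step 2 is taken to be the one that gives (R)-8, to be confirmed in the first run.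

**Step 1**
Reactants: 1 7-bromohept-1-ene; 2 (E)-1-bromoprop-1-ene
Product: 4 (8E)-deca-1,8-diene, via hept-6-enylmagnesium bromide 3 (not isolated)
Conditions: Mg, THF, 40 °C; then 2, Fe(acac)3 (3 mol %), THF/NMP, 0 °C
Reagents that add atoms: none
Why: Iron-catalysed Kumada-type alkyl–alkenyl cross-coupling of the primary alkylmagnesium bromide with the alkenyl bromide proceeds with retention of the E geometry and leaves the terminal alkene untouched; no stereocentre is formed.

**Step 2**
Reactants: 4 (8E)-deca-1,8-diene; 5 tropone (cyclohepta-2,4,6-trien-1-one)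
Product: 8 (2R)-2-[(8E)-dec-8-en-1-yl]cyclohepta-3,5-dien-1-one, via alkylzirconocene chloride 6 (not isolated), via zirconium trienolate 7 (not isolated)
Conditions: 4 (1.6 equiv), Cp2Zr(H)Cl (1.4 equiv), CH2Cl2, 25 °C; then 5, CuCl (10 mol %), AgNTf2 (12 mol %), (S)-BINOL-derived N,N-bis[(R)-1-phenylethyl]phosphoramidite (11 mol %), t-BuOMe, 0 °C; sat. aq NH4Cl, 0 °C; used crude and cold
Reagents that add atoms: none
Why: Proposed new method: copper–phosphoramidite-catalysed enantioselective 1,8-conjugate addition of an alkylzirconocene (from chemoselective hydrozirconation of the terminal alkene of 4) to tropone, in which Zr-to-Cu transmetalation gives a chiral alkyl complex of monovalent copper that binds one of the two homotopic C2=C3/C6=C7 edges of the flat trienone and delivers the alkyl group to C2, the position attacked in the known uncatalysed 1,8-additions of alkylmagnesium halides and cuprates to tropone, leaving a fully conjugated trienolate that is protonated at C7 on work-up so that the new α-stereocentre (R, fixed by the ligand enantiomer) is never enolised; the closest known reactions are the copper–phosphoramidite-catalysed asymmetric 1,4- and 1,6-conjugate additions of alkylzirconocenes to cyclic enones and dienones.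

**Step 3**
Reactants: 9 sorbic acid ((2E,4E)-hexa-2,4-dienoic acid)
Product: 10 methyl (2E,4E)-hexa-2,4-dienoate
Conditions: MeOH, H2SO4 (cat.), reflux
Reagents that add atoms: methanol (CO)
Why: Fischer esterification of the conjugated acid leaves both E double bonds untouched and forms no stereocentre.

**Step 4**
Reactants: 10 methyl (2E,4E)-hexa-2,4-dienoate
Product: 11 methyl (2E,4E)-6-bromohexa-2,4-dienoate
Conditions: NBS, (PhCO2)2 (cat.), PhCl, 100 °C
Reagents that add atoms: N-bromosuccinimide (O=C1CCC(=O)N1Br)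
Why: Wohl–Ziegler allylic bromination goes through the pentadienyl radical and gives the terminal, fully conjugated (2E,4E) primary bromide as the main product; no stereocentre is formed.

**Step 5**
Reactants: 8 (2R)-2-[(8E)-dec-8-en-1-yl]cyclohepta-3,5-dien-1-one; 11 methyl (2E,4E)-6-bromohexa-2,4-dienoate
Product: 15 methyl (2E,4E)-6-[(1S,8R)-8-[(8E)-dec-8-en-1-yl]-2-oxocycloocta-4,6-dien-1-yl]hexa-2,4-dienoate, via lithium alkoxide 12 (not isolated), via lithium carbenoid 13 (not isolated), via lithium enolate 14 (not isolated)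
Conditions: CH2Br2, LiTMP (lithium 2,2,6,6-tetramethylpiperidide), THF/Et2O, −100 °C, then 8; n-BuLi (1.3 equiv), −100 to −20 °C; then DMPU, 11 (1.5 equiv), −78 to −20 °C
Reagents that add atoms: dibromomethane (BrCBr)
Why: β-Oxido carbenoid ring enlargement (dibromomethyllithium homologation of a ketone): 1,2-addition gives alkoxide 12, bromine–lithium exchange gives carbenoid 13, and a 1,2-shift of the more substituted, allylic ring carbon C2 (with retention, bromide leaving) expands the ring to eight members and gives, regiospecifically, enolate 14 between the carbonyl and the new carbon, whose SN2 alkylation by allylic bromide 11 takes place anti to the adjacent decenyl group and so sets the second stereocentre trans (S), which is also the thermodynamic epimer.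

**Step 6**
Reactants: 15 methyl (2E,4E)-6-[(1S,8R)-8-[(8E)-dec-8-en-1-yl]-2-oxocycloocta-4,6-dien-1-yl]hexa-2,4-dienoate
Product: 17 methyl (2E,4E)-6-[(1S,8R)-8-[(8E)-dec-8-en-1-yl]-2-{[(trifluoromethyl)sulfonyl]oxy}cycloocta-2,4,6-trien-1-yl]hexa-2,4-dienoate, via potassium trienolate 16 (not isolated)
Conditions: PhNTf2, then KN(SiMe3)2 (1.05 equiv), THF, −78 to −30 °C; crude product kept below 0 °C
Reagents that add atoms: N-phenylbis(trifluoromethanesulfonimide) (O=S(=O)(N(c1ccccc1)S(=O)(=O)C(F)(F)F)C(F)(F)F)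
Why: Enol triflate formation: the hindered base removes a proton from the unhindered CH2 that is both α to the ketone and allylic to the diene, the fully conjugated trienolate is O-sulfonylated by PhNTf2, and neither stereocentre is touched.

**Step 7**
Reactants: 17 methyl (2E,4E)-6-[(1S,8R)-8-[(8E)-dec-8-en-1-yl]-2-{[(trifluoromethyl)sulfonyl]oxy}cycloocta-2,4,6-trien-1-yl]hexa-2,4-dienoate
Product: 20 target CNP0133550.1, via cyclooctatriene 18 (not isolated), via bicyclooctadiene 19 (not isolated)
Conditions: Pd(OAc)2 (5 mol %), PPh3 (12 mol %), HCO2H (2 equiv), n-Bu3N (3 equiv), DMF, 25 °C, 1 h; then short silica plug, PhMe (0.01 M), BHT, 100 °C, 14 h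
Reagents that add atoms: none
Why: Palladium-catalysed formate reduction of the enol triflate (oxidative addition to zerovalent palladium, formate-to-hydride exchange, reductive elimination) gives triene 18, which on heating undergoes reversible disrotatory 6π electrocyclisation and then an intramolecular Diels–Alder reaction of the (E,E)-dienoate with the neighbouring ring alkene of the diastereomer 19 that carries the arm on the concave face; the two stereocentres set in steps 2 and 5 (C1 and C8) are untouched and dictate C2 and C7 (cis ring fusion) and, through the exo-type transition state enforced by the three-atom tether, C5, C6, C10 and C13.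

**Compound list**
1 | 7-bromohept-1-ene | C=CCCCCCBr | starting material
2 | (E)-1-bromoprop-1-ene | C/C=C/Br | starting material
3 | hept-6-en-1-ylmagnesium bromide | C=CCCCCC[Mg]Br | intermediate
4 | (8E)-deca-1,8-diene | C/C=C/CCCCCC=C | intermediate
5 | tropone (cyclohepta-2,4,6-trien-1-one) | O=C1C=CC=CC=C1 | starting material
6 | chloro[(8E)-dec-8-en-1-yl]zirconocene, Cp2Zr(Cl)R (ionic depiction) | C/C=C/CCCCCC[CH2-].[Cl-].[Zr+4].c1cc[cH-]c1.c1cc[cH-]c1 | intermediate
7 | chlorozirconocene (7R)-7-[(8E)-dec-8-en-1-yl]cyclohepta-1,3,5-trien-1-olate (ionic depiction) | C/C=C/CCCCCCC[C@@H]1C=CC=CC=C1[O-].[Cl-].[Zr+4].c1cc[cH-]c1.c1cc[cH-]c1 | intermediate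
8 | (2R)-2-[(8E)-dec-8-en-1-yl]cyclohepta-3,5-dien-1-one | C/C=C/CCCCCCC[C@@H]1C=CC=CCC1=O | intermediate
9 | sorbic acid, (2E,4E)-hexa-2,4-dienoic acid | C/C=C/C=C/C(=O)O | starting material
10 | methyl (2E,4E)-hexa-2,4-dienoate | C/C=C/C=C/C(=O)OC | intermediate
11 | methyl (2E,4E)-6-bromohexa-2,4-dienoate | BrC/C=C/C=C/C(=O)OC | intermediate
12 | lithium (2R)-1-(dibromomethyl)-2-[(8E)-dec-8-en-1-yl]cyclohepta-3,5-dien-1-olate (both C1 epimers) | C/C=C/CCCCCCC[C@@H]1C=CC=CCC1([O-])C(Br)Br.[Li+] | intermediate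
13 | lithium (2R)-1-[bromo(lithio)methyl]-2-[(8E)-dec-8-en-1-yl]cyclohepta-3,5-dien-1-olate (β-oxido carbenoid) | C/C=C/CCCCCCC[C@@H]1C=CC=CCC1([O-])[CH-]Br.[Li+].[Li+] | intermediate
14 | lithium (3R)-3-[(8E)-dec-8-en-1-yl]cycloocta-1,4,6-trien-1-olate | C/C=C/CCCCCCC[C@@H]1/C=C\C=C/C/C([O-])=C\1.[Li+] | intermediate
15 | methyl (2E,4E)-6-[(1S,8R)-8-[(8E)-dec-8-en-1-yl]-2-oxocycloocta-4,6-dien-1-yl]hexa-2,4-dienoate | C/C=C/CCCCCCC[C@@H]1/C=C\C=C/CC(=O)[C@H]1C/C=C/C=C/C(=O)OC | intermediate
16 | potassium (7R,8S)-7-[(8E)-dec-8-en-1-yl]-8-[(2E,4E)-6-methoxy-6-oxohexa-2,4-dien-1-yl]cycloocta-1,3,5-trien-1-olate | C/C=C/CCCCCCC[C@@H]1/C=C\C=C/C=C([O-])\[C@H]1C/C=C/C=C/C(=O)OC.[K+] | intermediate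
17 | methyl (2E,4E)-6-[(1S,8R)-8-[(8E)-dec-8-en-1-yl]-2-{[(trifluoromethyl)sulfonyl]oxy}cycloocta-2,4,6-trien-1-yl]hexa-2,4-dienoate | C/C=C/CCCCCCC[C@@H]1/C=C\C=C/C=C(OS(=O)(=O)C(F)(F)F)\[C@H]1C/C=C/C=C/C(=O)OC | intermediate
18 | methyl (2E,4E)-6-[(1R,8R)-8-[(8E)-dec-8-en-1-yl]cycloocta-2,4,6-trien-1-yl]hexa-2,4-dienoate | C/C=C/CCCCCCC[C@@H]1/C=C\C=C/C=C\[C@H]1C/C=C/C=C/C(=O)OC | intermediate
19 | methyl (2E,4E)-6-[(1R,6S,7S,8S)-8-[(8E)-dec-8-en-1-yl]bicyclo[4.2.0]octa-2,4-dien-7-yl]hexa-2,4-dienoate | C/C=C/CCCCCCC[C@@H]1[C@H]2C=CC=C[C@H]2[C@H]1C/C=C/C=C/C(=O)OC | intermediate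
20 | CNP0133550.1, methyl ester of the 4-6-5-6 tetracycle: cyclobutane C1-C2-C7-C8, cyclohexene C2-C3=C4-C5-C6-C7, cyclopentane C6-C7-C8-C9-C10, cyclohexene C5-C6-C10-C11=C12-C13; (8E)-dec-8-enyl on C1, CO2Me on C13; H2, H7, H8, H6 and H5 mutually cis, H1 trans to H2 and H8, H10 trans to H6, H13 cis to H10 | C/C=C/CCCCCCC[C@@H]1[C@H]2C=C[C@@H]3[C@@H]4[C@H]2[C@H]1C[C@H]4C=C[C@H]3C(=O)OC | target

**Totals**
Total steps: 7. Longest linear sequence: 5 (steps 1, 2, 5, 6, 7).

**Steps most likely to fail**

Step 2 (the new catalytic step). The enantioselectivity is unproven, and the α-stereocentre of 8 is base-labile. Fallback (known chemistry), setting out from 4 and 5 and coming back at 8: alkylzirconocene 6, made from 4 as in step 2, is quenched with NBS to give (2E)-10-bromodec-2-ene F1. With Mg in THF this gives (8E)-dec-8-en-1-ylmagnesium bromide F2, which adds to tropone 5 without catalyst in the established 1,8-sense to give racemic 2-[(8E)-dec-8-en-1-yl]cyclohepta-3,5-dien-1-one F3. Preparative chromatography on a chiral stationary phase separates 8 from (2S)-2-[(8E)-dec-8-en-1-yl]cyclohepta-3,5-dien-1-one F4. F4 is re-racemised by a trace of Et3N through the achiral trienol and recycled, and the route continues at 8.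

Step 5 (ring expansion and alkylation in one flask). The unsubstituted CH2 may migrate instead of C2, the carbenoid may decompose before the shift, or the enolate may scramble to the more acidic allylic side before it is alkylated. Fallback, setting out from 8 and coming back at 15:
- 8 is added to bis(phenylsulfanyl)methyllithium (from bis(phenylsulfanyl)methane and n-BuLi, THF, −78 °C) to give (2R)-1-[bis(phenylsulfanyl)methyl]-2-[(8E)-dec-8-en-1-yl]cyclohepta-3,5-dien-1-ol F5.
- (CuOTf)2·C6H6 and i-Pr2NEt in benzene give (3R)-3-[(8E)-dec-8-en-1-yl]-2-(phenylsulfanyl)cycloocta-4,6-dien-1-one F6. Thiophilic monovalent copper removes one thiolate, and the sulfur-stabilised cation triggers a pinacol-type shift of the more substituted ring carbon.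
- NaH and then 11 alkylate the sulfur-activated carbon only, giving methyl (2E,4E)-6-[(8R)-8-[(8E)-dec-8-en-1-yl]-2-oxo-1-(phenylsulfanyl)cycloocta-4,6-dien-1-yl]hexa-2,4-dienoate F7.
- SmI2 (THF/MeOH, −78 °C) removes the phenylsulfanyl group, and DBU equilibrates the product to the trans keto ester 15.

Step 6 (enol triflate). If 17 undergoes 6π closure before it is reduced, it becomes a tertiary allylic triflate that ionises. Fallback, setting out from 15 and coming back at 18: NaBH4 (MeOH, 0 °C) reduces only the ketone to methyl (2E,4E)-6-[(1S,8R)-8-[(8E)-dec-8-en-1-yl]-2-hydroxycycloocta-4,6-dien-1-yl]hexa-2,4-dienoate F8. MsCl/Et3N gives methyl (2E,4E)-6-[(1S,8R)-8-[(8E)-dec-8-en-1-yl]-2-(methanesulfonyloxy)cycloocta-4,6-dien-1-yl]hexa-2,4-dienoate F9. DBU (PhMe, 25–60 °C) removes the allylic proton in an E2 elimination to give triene 18, which is heated as in step 7.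

**Further compounds**
F1 | step 2 | (2E)-10-bromodec-2-ene | C/C=C/CCCCCCCBr
F2 | step 2 | (8E)-dec-8-en-1-ylmagnesium bromide | C/C=C/CCCCCCC[Mg]Br
F3 | step 2 | racemic 2-[(8E)-dec-8-en-1-yl]cyclohepta-3,5-dien-1-one | C/C=C/CCCCCCCC1C=CC=CCC1=O
F4 | step 2 | (2S)-2-[(8E)-dec-8-en-1-yl]cyclohepta-3,5-dien-1-one | C/C=C/CCCCCCC[C@H]1C=CC=CCC1=O
F5 | step 5 | (2R)-1-[bis(phenylsulfanyl)methyl]-2-[(8E)-dec-8-en-1-yl]cyclohepta-3,5-dien-1-ol (C1 epimers) | C/C=C/CCCCCCC[C@@H]1C=CC=CCC1(O)C(Sc1ccccc1)Sc1ccccc1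
F6 | step 5 | (3R)-3-[(8E)-dec-8-en-1-yl]-2-(phenylsulfanyl)cycloocta-4,6-dien-1-one (C2 epimers) | C/C=C/CCCCCCC[C@@H]1/C=C\C=C/CC(=O)C1Sc1ccccc1
F7 | step 5 | methyl (2E,4E)-6-[(8R)-8-[(8E)-dec-8-en-1-yl]-2-oxo-1-(phenylsulfanyl)cycloocta-4,6-dien-1-yl]hexa-2,4-dienoate (C1 epimers) | C/C=C/CCCCCCC[C@@H]1/C=C\C=C/CC(=O)C1(Sc1ccccc1)C/C=C/C=C/C(=O)OC
F8 | step 6 | methyl (2E,4E)-6-[(1S,8R)-8-[(8E)-dec-8-en-1-yl]-2-hydroxycycloocta-4,6-dien-1-yl]hexa-2,4-dienoate (carbinol epimers) | C/C=C/CCCCCCC[C@@H]1/C=C\C=C/CC(O)[C@H]1C/C=C/C=C/C(=O)OC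
F9 | step 6 | methyl (2E,4E)-6-[(1S,8R)-8-[(8E)-dec-8-en-1-yl]-2-(methanesulfonyloxy)cycloocta-4,6-dien-1-yl]hexa-2,4-dienoate (epimers at the sulfonate carbon) | C/C=C/CCCCCCC[C@@H]1/C=C\C=C/CC(OS(C)(=O)=O)[C@H]1C/C=C/C=C/C(=O)OC
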